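## Retrosynthetic overview

- The target comes from the 19-hydroxy acid and tigloyl chloride (last step); the 19-hydroxy acid comes from a 3β,19-diol ester by radical removal of the 3-oxygen through a cyclic thiocarbonate.
- Key disconnection: C4–C5 and C9–C10 of the decalin are opened together to an acyclic C20 (2Z,6E,10E)-trienoate ending in a (2S,3R)-epoxy alcohol. Ring A closes first and ring B second in one cationic cascade; the epoxide fixes the absolute configuration and the (Z)-hydroxymethyl arm becomes the axial C19.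
- The epoxide comes from Sharpless epoxidation of the (14Z)-allylic alcohol; its Z-trisubstituted tail comes from an sp3–sp2 Suzuki coupling of a diene-derived borane with (Z)-3-iodo-2-methylprop-2-en-1-ol.
- The Z-enoate head and chain come from geranyl bromide and methyl acetoacetate (dianion alkylation, E-enol triflate, methylation), then SeO2 oxidation and methylenation.

Assumption: the SMILES is read as the normal-series labdane (4S,5R,9S,10R; 5α-H, 9α-H, 10β-CH3) with the acyloxymethyl group axial on C4 (C19, 4β), a 13Z acid side chain and an E (tiglate) ester; labdane numbering is used for all bicyclic compounds.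

## Route

Step 1
Reactants: 1 prop-2-yn-1-ol
Product: 3 (2Z)-3-iodo-2-methylprop-2-en-1-ol, via alkenylmagnesium alkoxide 2 (not isolated)
Conditions: MeMgBr (2.3 equiv), CuI (10 mol%), THF, −10 °C → rt; then I2, −20 → 0 °C; aqueous quench
Reagents that add atoms: methylmagnesium bromide, C[Mg]Br; iodine, [I][I]
Why: Copper-catalysed anti-carbomagnesiation of the propargylic alkoxide (Duboudin–Jousseaume) puts CH3 on C2 and Mg on C3 inside a five-membered chelate, so iodinolysis with retention gives the Z-iodide (I cis to CH2OH).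

Step 2
Reactants: 4 geranyl bromide [(2E)-1-bromo-3,7-dimethylocta-2,6-diene]; 5 methyl acetoacetate
Product: 7 methyl (6E)-7,11-dimethyl-3-oxododeca-6,10-dienoate, via acetoacetate dianion 6 (not isolated)
Conditions: NaH then n-BuLi, THF, 0 °C; add 4, 0 °C → rt; dilute HCl quench
Reagents that add atoms: none
Why: Weiler dianion alkylation, in which the more basic terminal carbanion displaces the allylic bromide (SN2) and the E alkene of the geranyl unit is untouched.

Step 3
Reactants: 7 methyl (6E)-7,11-dimethyl-3-oxododeca-6,10-dienoate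
Product: 8 methyl (2E,6E)-7,11-dimethyl-3-{[(trifluoromethyl)sulfonyl]oxy}dodeca-2,6,10-trienoate
Conditions: Tf2O, 25% aq. Me4NOH, toluene, 0 °C → rt
Reagents that add atoms: trifluoromethanesulfonic anhydride, O=S(=O)(OS(=O)(=O)C(F)(F)F)C(F)(F)F
Why: O-sulfonylation of the β-keto ester enolate; the non-chelated tetramethylammonium enolate reacts in its extended form and gives the E-enol triflate (OTf trans to CO2Me), which fixes the later 2Z geometry.

Step 4
Reactants: 8 methyl (2E,6E)-7,11-dimethyl-3-{[(trifluoromethyl)sulfonyl]oxy}dodeca-2,6,10-trienoate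
Product: 9 methyl (2Z,6E)-3,7,11-trimethyldodeca-2,6,10-trienoate
Conditions: MeMgBr, Fe(acac)3 (5 mol%), THF/NMP, −30 °C
Reagents that add atoms: methylmagnesium bromide, C[Mg]Br
Why: Iron-catalysed (Kochi–Fürstner) cross-coupling of the alkenyl triflate proceeds with retention, so CH3 takes the place of OTf and the chain ends up cis to CO2Me (2Z).

Step 5
Reactants: 9 methyl (2Z,6E)-3,7,11-trimethyldodeca-2,6,10-trienoate
Product: 11 methyl (2Z,6E,10E)-3,7,11-trimethyl-12-oxododeca-2,6,10-trienoate, via allylic alcohol 10 (not isolated)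
Conditions: SeO2 (0.3 equiv), t-BuOOH, salicylic acid (cat.), CH2Cl2, 0 °C → rt; filter; then MnO2, CH2Cl2, rt
Reagents that add atoms: tert-butyl hydroperoxide, CC(C)(C)OO
Why: Sharpless–Umbreit SeO2 allylic oxidation (ene reaction, then [2,3]-shift) attacks the E-methyl of the electron-rich terminal trisubstituted alkene, and MnO2 carries the alcohol/aldehyde mixture to the single (10E)-enal.

Step 6
Reactants: 11 methyl (2Z,6E,10E)-3,7,11-trimethyl-12-oxododeca-2,6,10-trienoate
Product: 12 methyl (2Z,6E,10E)-3,7,11-trimethyltrideca-2,6,10,12-tetraenoate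
Conditions: Ph3PCH3Br, NaN(SiMe3)2, THF, 0 °C; then 11, −78 → 0 °C
Reagents that add atoms: methyltriphenylphosphonium bromide, C[P+](c1ccccc1)(c1ccccc1)c1ccccc1.[Br-]
Why: Wittig methylenation of the aldehyde, which is far more electrophilic than the β,β-disubstituted enoate; no alkene geometry is touched.

Step 7
Reactants: 12 methyl (2Z,6E,10E)-3,7,11-trimethyltrideca-2,6,10,12-tetraenoate; 3 (2Z)-3-iodo-2-methylprop-2-en-1-ol
Product: 14 methyl (2Z,6E,10E,14Z)-16-hydroxy-3,7,11,15-tetramethylhexadeca-2,6,10,14-tetraenoate, via alkyl-9-BBN borane 13 (not isolated)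
Conditions: 9-BBN, THF, 0 °C → rt; then 3, Pd(dppf)Cl2 (5 mol%), AsPh3, Cs2CO3, DMF/H2O, rt
Reagents that add atoms: none
Why: 9-BBN hydroborates only the monosubstituted end of the diene (anti-Markovnikov, as for 4,8-dimethylnona-1,3,7-triene in the homogeraniol synthesis), and the B-alkyl Suzuki–Miyaura coupling replaces iodine with retention, so the new chain is cis to CH2OH (14Z).

Step 8
Reactants: 14 methyl (2Z,6E,10E,14Z)-16-hydroxy-3,7,11,15-tetramethylhexadeca-2,6,10,14-tetraenoate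
Product: 15 methyl (2Z,6E,10E)-13-[(2S,3R)-3-(hydroxymethyl)-3-methyloxiran-2-yl]-3,7,11-trimethyltrideca-2,6,10-trienoate
Conditions: Ti(OiPr)4 (10 mol%), D-(−)-diisopropyl tartrate (12 mol%), t-BuOOH, 4 Å MS, CH2Cl2, −20 °C
Reagents that add atoms: tert-butyl hydroperoxide, CC(C)(C)OO
Why: Katsuki–Sharpless asymmetric epoxidation acts only on the allylic-alcohol alkene, and the D-tartrate catalyst delivers oxygen to the face that gives the (2S,3R)-oxirane (the mirror image of the L-tartrate result for 2-methyl-(Z)-allylic alcohols; about 90% ee is typical for this substitution pattern).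

Step 9
Reactants: 15 methyl (2Z,6E,10E)-13-[(2S,3R)-3-(hydroxymethyl)-3-methyloxiran-2-yl]-3,7,11-trimethyltrideca-2,6,10-trienoate
Product: 16 methyl (3S,4S,5R,9S,10R,13Z)-3,19-dihydroxylabda-7,13-dien-15-oate
Conditions: MeAlCl2 (3.5 equiv), CH2Cl2, −90 → −78 °C; then Et3N, aq. NaHCO3
Reagents that add atoms: none
Why: Lewis-acid epoxide-initiated cation–olefin bicyclization (van Tamelen/Corey type) through a chair–chair fold (Stork–Eschenmoser): the first equivalent of MeAlCl2 turns the 19-OH into an aluminium alkoxide that chelates the epoxide, C5 attacks C4 with inversion anti to the breaking C4–O bond so that the (Z)-CH2O arm becomes the axial 4β-CH2OH (C19) and the epoxide oxygen the equatorial 3β-OH, anti addition across the 10E and 6E alkenes closes ring A and then ring B as the trans-decalin with 5α-H, 10β-CH3 and the equatorial 9β side chain, the aluminium-bound enoate stays out, and the C8 cation loses the axial 7α-H to give the 7-ene.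

Step 10
Reactants: 16 methyl (3S,4S,5R,9S,10R,13Z)-3,19-dihydroxylabda-7,13-dien-15-oate
Product: 17 methyl (3S,4S,5R,9S,10R,13Z)-3,19-(thiocarbonyldioxy)labda-7,13-dien-15-oate
Conditions: 1,1'-thiocarbonyldiimidazole, DMAP (cat.), toluene, 80 °C
Reagents that add atoms: 1,1'-thiocarbonyldiimidazole, S=C(n1ccnc1)n1ccnc1
Why: Thiocarbonyl transfer joins the cis-1,3-diol (equatorial 3β-OH, axial 4β-CH2OH) into a six-membered cyclic thiocarbonate, the same 3,19-bridge that andrographolide-type diols form readily; no stereocentre changes.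

Step 11
Reactants: 17 methyl (3S,4S,5R,9S,10R,13Z)-3,19-(thiocarbonyldioxy)labda-7,13-dien-15-oate
Product: 19 (4S,5R,9S,10R,13Z)-19-hydroxylabda-7,13-dien-15-oic acid, via stannyl thiolcarbonate 18 (not isolated)
Conditions: Bu3SnH, AIBN (cat.), toluene, 100 °C; then LiOH, THF/MeOH/H2O, 40 °C; dilute HCl
Reagents that add atoms: lithium hydroxide, [Li+].[OH-]
Why: Barton radical deoxygenation of a cyclic thiocarbonate: the tributylstannyl radical adds to sulfur and the adduct fragments toward the more stable secondary C3 radical (not the primary neopentyl C19 radical), which takes H from Bu3SnH, and LiOH then cleaves the remaining C19 O–C(=O)–S–SnBu3 group together with the methyl ester; C3 becomes CH2 and the other stereocentres are untouched.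

Step 12
Reactants: 19 (4S,5R,9S,10R,13Z)-19-hydroxylabda-7,13-dien-15-oic acid; 20 tigloyl chloride [(2E)-2-methylbut-2-enoyl chloride]
Product: 22 (4S,5R,9S,10R,13Z)-19-{[(2E)-2-methylbut-2-enoyl]oxy}labda-7,13-dien-15-oic acid (the target), via mixed anhydride 21 (not isolated)
Conditions: 20 (3 equiv), DMAP (cat.), pyridine, CH2Cl2, 0 → 40 °C; then H2O/THF, rt
Reagents that add atoms: water, O
Why: DMAP-catalysed O-acylation (nucleophilic catalysis) of the neopentyl 19-OH by the acid chloride, with the carboxylic acid tied up as a mixed anhydride that water hydrolyses back to the free acid; tiglate E geometry, the 13Z alkene and all stereocentres are kept.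

## Compound list

1 | prop-2-yn-1-ol | C#CCO | starting material
2 | bromomagnesium (2Z)-3-(bromomagnesio)-2-methylprop-2-en-1-olate | Br[Mg]OC/C(C)=C\[Mg]Br | intermediate (not isolated)
3 | (2Z)-3-iodo-2-methylprop-2-en-1-ol | OC/C(C)=C\I | intermediate
4 | geranyl bromide, (2E)-1-bromo-3,7-dimethylocta-2,6-diene | BrC/C=C(\C)CCC=C(C)C | starting material
5 | methyl acetoacetate | COC(=O)CC(C)=O | starting material
6 | sodium lithium dianion of methyl acetoacetate | [Na+].[Li+].COC(=O)[CH-]C(=O)[CH2-] | intermediate (not isolated)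
7 | methyl (6E)-7,11-dimethyl-3-oxododeca-6,10-dienoate | COC(=O)CC(=O)CC/C=C(\C)CCC=C(C)C | intermediate
8 | methyl (2E,6E)-7,11-dimethyl-3-{[(trifluoromethyl)sulfonyl]oxy}dodeca-2,6,10-trienoate | COC(=O)/C=C(/OS(=O)(=O)C(F)(F)F)CC/C=C(\C)CCC=C(C)C | intermediate
9 | methyl (2Z,6E)-3,7,11-trimethyldodeca-2,6,10-trienoate | COC(=O)/C=C(/C)CC/C=C(\C)CCC=C(C)C | intermediate
10 | methyl (2Z,6E,10E)-12-hydroxy-3,7,11-trimethyldodeca-2,6,10-trienoate | COC(=O)/C=C(/C)CC/C=C(\C)CC/C=C(\C)CO | intermediate (not isolated)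
11 | methyl (2Z,6E,10E)-3,7,11-trimethyl-12-oxododeca-2,6,10-trienoate | COC(=O)/C=C(/C)CC/C=C(\C)CC/C=C(\C)C=O | intermediate
12 | methyl (2Z,6E,10E)-3,7,11-trimethyltrideca-2,6,10,12-tetraenoate | COC(=O)/C=C(/C)CC/C=C(\C)CC/C=C(\C)C=C | intermediate
13 | methyl (2Z,6E,10E)-13-(9-borabicyclo[3.3.1]nonan-9-yl)-3,7,11-trimethyltrideca-2,6,10-trienoate | COC(=O)/C=C(/C)CC/C=C(\C)CC/C=C(\C)CCB1C2CCCC1CCC2 | intermediate (not isolated)
14 | methyl (2Z,6E,10E,14Z)-16-hydroxy-3,7,11,15-tetramethylhexadeca-2,6,10,14-tetraenoate | COC(=O)/C=C(/C)CC/C=C(\C)CC/C=C(\C)CC/C=C(/C)CO | intermediate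
15 | methyl (2Z,6E,10E)-13-[(2S,3R)-3-(hydroxymethyl)-3-methyloxiran-2-yl]-3,7,11-trimethyltrideca-2,6,10-trienoate | COC(=O)/C=C(/C)CC/C=C(\C)CC/C=C(\C)CC[C@@H]1O[C@]1(C)CO | intermediate
16 | methyl (3S,4S,5R,9S,10R,13Z)-3,19-dihydroxylabda-7,13-dien-15-oate (3β-OH; axial 4β-CH2OH; 5α-H; 9α-H; 10β-CH3) | OC[C@@]1(C)[C@@H](O)CC[C@]2(C)[C@@H](CC/C(C)=C\C(=O)OC)C(C)=CC[C@@H]12 | intermediate
17 | methyl (3S,4S,5R,9S,10R,13Z)-3,19-(thiocarbonyldioxy)labda-7,13-dien-15-oate (six-membered cyclic thiocarbonate across O3 and O19) | S=C1OC[C@@]2(C)[C@@H](O1)CC[C@]3(C)[C@@H](CC/C(C)=C\C(=O)OC)C(C)=CC[C@@H]23 | intermediate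
18 | methyl (4S,5R,9S,10R,13Z)-19-({[(tributylstannyl)sulfanyl]carbonyl}oxy)labda-7,13-dien-15-oate | CCCC[Sn](CCCC)(CCCC)SC(=O)OC[C@@]1(C)CCC[C@]2(C)[C@@H](CC/C(C)=C\C(=O)OC)C(C)=CC[C@@H]12 | intermediate (not isolated)
19 | (4S,5R,9S,10R,13Z)-19-hydroxylabda-7,13-dien-15-oic acid | OC[C@@]1(C)CCC[C@]2(C)[C@@H](CC/C(C)=C\C(=O)O)C(C)=CC[C@@H]12 | intermediate
20 | tigloyl chloride, (2E)-2-methylbut-2-enoyl chloride | C/C=C(\C)C(=O)Cl | starting material
21 | mixed anhydride of (4S,5R,9S,10R,13Z)-19-{[(2E)-2-methylbut-2-enoyl]oxy}labda-7,13-dien-15-oic acid with (2E)-2-methylbut-2-enoic acid | C/C=C(\C)C(=O)OC[C@@]1(C)CCC[C@]2(C)[C@@H](CC/C(C)=C\C(=O)OC(=O)/C(C)=C/C)C(C)=CC[C@@H]12 | intermediate (not isolated)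
22 | (4S,5R,9S,10R,13Z)-19-{[(2E)-2-methylbut-2-enoyl]oxy}labda-7,13-dien-15-oic acid (CNP0249147.2) | C/C=C(\C)C(=O)OC[C@@]1(C)CCC[C@]2(C)[C@@H](CC/C(C)=C\C(=O)O)C(C)=CC[C@@H]12 | target

## Step count and weak points

Total step count: 12. Longest linear sequence: 11 steps (4 to 22, steps 2–12); step 1 is a one-step side branch.

Three steps most likely to fail:

Step 9 (bicyclization of the free epoxy alcohol). The aluminium alkoxide may divert the epoxide (Payne-type epoxide migration, hydride shift to a β-hydroxy aldehyde, 5-exo opening), and proton loss may give some 8(17)- or 8-ene beside the 7-ene. Fallback, from 15 back to 16: mask the hydroxyl so that ionisation is driven only by an external Lewis acid on the oxirane oxygen. TBSCl/imidazole (DMF) gives methyl (2Z,6E,10E)-13-[(2S,3R)-3-({[tert-butyl(dimethyl)silyl]oxy}methyl)-3-methyloxiran-2-yl]-3,7,11-trimethyltrideca-2,6,10-trienoate F1. MeAlCl2 (CH2Cl2, −78 °C) cyclises it to methyl (3S,4S,5R,9S,10R,13Z)-19-{[tert-butyl(dimethyl)silyl]oxy}-3-hydroxylabda-7,13-dien-15-oate F2. HF·pyridine (THF) removes the silyl group and gives 16.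

Step 11 (deoxygenation through the cyclic thiocarbonate). Part of the radical adduct may fragment toward C19, giving the 19-deoxy 3-ol, and the one-flask hydrolysis may be incomplete. Fallback, from 16 back to 19: differentiate the two hydroxyls and remove the secondary one by an acyclic Barton–McCombie reaction. TBDPSCl/imidazole silylates the primary hydroxyl to give methyl (3S,4S,5R,9S,10R,13Z)-19-{[tert-butyl(diphenyl)silyl]oxy}-3-hydroxylabda-7,13-dien-15-oate F3. Thiocarbonyldiimidazole/DMAP (toluene, 90 °C) gives methyl (3S,4S,5R,9S,10R,13Z)-19-{[tert-butyl(diphenyl)silyl]oxy}-3-[(1H-imidazol-1-ylcarbonothioyl)oxy]labda-7,13-dien-15-oate F4. Bu3SnH/AIBN (toluene, 100 °C) gives methyl (4S,5R,9S,10R,13Z)-19-{[tert-butyl(diphenyl)silyl]oxy}labda-7,13-dien-15-oate F5. Bu4NF and then LiOH give 19.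

Step 12 (acylation beside a free acid). The hindered axial neopentyl alcohol may react slowly, and the transient mixed anhydride could scramble the 13Z alkene or give dimeric esters. Fallback, from 19 back to 22: mask the acid first. Allyl bromide/K2CO3 (DMF) gives prop-2-en-1-yl (4S,5R,9S,10R,13Z)-19-hydroxylabda-7,13-dien-15-oate F6. Tigloyl chloride/DMAP/pyridine gives prop-2-en-1-yl (4S,5R,9S,10R,13Z)-19-{[(2E)-2-methylbut-2-enoyl]oxy}labda-7,13-dien-15-oate F7. Pd(PPh3)4 with morpholine (THF, rt) removes the allyl group and gives 22.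

## Further compounds

F1 | step 9 | methyl (2Z,6E,10E)-13-[(2S,3R)-3-({[tert-butyl(dimethyl)silyl]oxy}methyl)-3-methyloxiran-2-yl]-3,7,11-trimethyltrideca-2,6,10-trienoate | COC(=O)/C=C(/C)CC/C=C(\C)CC/C=C(\C)CC[C@@H]1O[C@]1(C)CO[Si](C)(C)C(C)(C)C
F2 | step 9 | methyl (3S,4S,5R,9S,10R,13Z)-19-{[tert-butyl(dimethyl)silyl]oxy}-3-hydroxylabda-7,13-dien-15-oate | CC(C)(C)[Si](C)(C)OC[C@@]1(C)[C@@H](O)CC[C@]2(C)[C@@H](CC/C(C)=C\C(=O)OC)C(C)=CC[C@@H]12
F3 | step 11 | methyl (3S,4S,5R,9S,10R,13Z)-19-{[tert-butyl(diphenyl)silyl]oxy}-3-hydroxylabda-7,13-dien-15-oate | CC(C)(C)[Si](c4ccccc4)(c5ccccc5)OC[C@@]1(C)[C@@H](O)CC[C@]2(C)[C@@H](CC/C(C)=C\C(=O)OC)C(C)=CC[C@@H]12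
F4 | step 11 | methyl (3S,4S,5R,9S,10R,13Z)-19-{[tert-butyl(diphenyl)silyl]oxy}-3-[(1H-imidazol-1-ylcarbonothioyl)oxy]labda-7,13-dien-15-oate | CC(C)(C)[Si](c4ccccc4)(c5ccccc5)OC[C@@]1(C)[C@@H](OC(=S)n3ccnc3)CC[C@]2(C)[C@@H](CC/C(C)=C\C(=O)OC)C(C)=CC[C@@H]12
F5 | step 11 | methyl (4S,5R,9S,10R,13Z)-19-{[tert-butyl(diphenyl)silyl]oxy}labda-7,13-dien-15-oate | CC(C)(C)[Si](c4ccccc4)(c5ccccc5)OC[C@@]1(C)CCC[C@]2(C)[C@@H](CC/C(C)=C\C(=O)OC)C(C)=CC[C@@H]12
F6 | step 12 | prop-2-en-1-yl (4S,5R,9S,10R,13Z)-19-hydroxylabda-7,13-dien-15-oate | OC[C@@]1(C)CCC[C@]2(C)[C@@H](CC/C(C)=C\C(=O)OCC=C)C(C)=CC[C@@H]12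
F7 | step 12 | prop-2-en-1-yl (4S,5R,9S,10R,13Z)-19-{[(2E)-2-methylbut-2-enoyl]oxy}labda-7,13-dien-15-oate | C/C=C(\C)C(=O)OC[C@@]1(C)CCC[C@]2(C)[C@@H](CC/C(C)=C\C(=O)OCC=C)C(C)=CC[C@@H]12
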